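**Route outline**

1. Late cuts: the enal goes back to a primary allylic alcohol. Its CH2OH carbon is cut from the vinyl carbon, which leaves an alkenyl C–B bond. Both ester C–O bonds are cut (senecioate on the side-chain carbinol, isovalerate on C3).
2. Key cut: the C2–C3 bond of the dihydrofuran ring (ring B). C3 is a benzylic carbinol carbon and C2 an O-aryl carbon carrying a 1-substituted vinyl group. This pair is the trace of a γ-aryloxyallyl metal adding to an ortho CHO group, with the formyl-bearing vinyl carbon of the target as the central carbon of an aryl allenyl ether.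
3. Earlier cuts: allenyl ether to propargyl ether, the phenol O–CH2 bond, the aryl–CHO bond ortho to the phenol oxygen, and the carbinol C–H bond, back to 4'-hydroxyacetophenone.
4. Forward order: the benzene ring (ring A) is bought. Ketone reduction, ortho-formylation, O-propargylation and isomerisation give an ortho-(allenyloxy)benzaldehyde. The copper-boryl step closes ring B. Two acylations, a one-carbon homologation of the alkenylboronate and two oxidations finish the side chain.
5. Stereochemistry: the side-chain (S) centre comes from asymmetric transfer hydrogenation. C2 and C3 are set together in the ring closure, cis through the chair transition state of a (Z)-allylcopper and (2R,3R) through the chiral bisphosphine on copper. Later steps touch none of the three centres.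

Key step: step 8

Assumption: which antipode of Ph-BPE leads to the (2R,3R) series cannot be predicted with certainty; whichever a first run shows to deliver that series is taken.

**Route**

Step 1
Reactants: 1 4'-hydroxyacetophenone
Product: 2 1-[4-(tert-butyldimethylsilyloxy)phenyl]ethanone
Conditions: TBSCl (1.1 equiv), imidazole (2 equiv), DMF, rt
Reagents that add atoms: tert-butyldimethylsilyl chloride (TBSCl), CC(C)(C)[Si](C)(C)Cl
Why: Imidazole-promoted O-silylation of the phenol removes the acidic OH, so that the ketone can be reduced in formic acid/triethylamine and the carbinol formed is not a free para-hydroxybenzylic alcohol.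

Step 2
Reactants: 2 1-[4-(tert-butyldimethylsilyloxy)phenyl]ethanone
Product: 3 (1S)-1-[4-(tert-butyldimethylsilyloxy)phenyl]ethanol
Conditions: RuCl(p-cymene)[(S,S)-TsDPEN] (1 mol %), HCO2H/Et3N (5:2), 40 °C
Reagents that add atoms: none
Why: Noyori asymmetric transfer hydrogenation of an aryl methyl ketone, in which the (S,S)-TsDPEN ruthenium hydride should deliver hydride to the Re face of the carbonyl group and so set the (S) carbinol centre.

Step 3
Reactants: 3 (1S)-1-[4-(tert-butyldimethylsilyloxy)phenyl]ethanol
Product: 4 tert-butyl{4-[(1S)-1-(tert-butyldimethylsilyloxy)ethyl]phenoxy}dimethylsilane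
Conditions: TBSCl (1.2 equiv), imidazole (2.5 equiv), DMF, rt
Reagents that add atoms: tert-butyldimethylsilyl chloride (TBSCl), CC(C)(C)[Si](C)(C)Cl
Why: Standard silylation of a secondary alcohol at oxygen, which leaves the stereocentre untouched and gives an ether that should survive the basic and organometallic steps up to step 10.

Step 4
Reactants: 4 tert-butyl{4-[(1S)-1-(tert-butyldimethylsilyloxy)ethyl]phenoxy}dimethylsilane
Product: 5 4-[(1S)-1-(tert-butyldimethylsilyloxy)ethyl]phenol
Conditions: K2CO3 (0.2 equiv), MeOH, 0 °C to rt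
Reagents that add atoms: none
Why: Base-catalysed methanolysis cleaves a phenolic silyl ether much faster than an alkyl silyl ether because phenoxide is the better leaving group at silicon, so only the aryl ether should be removed.

Step 5
Reactants: 5 4-[(1S)-1-(tert-butyldimethylsilyloxy)ethyl]phenol; 6 paraformaldehyde
Product: 8 5-[(1S)-1-(tert-butyldimethylsilyloxy)ethyl]-2-hydroxybenzaldehyde, via magnesium salicyl alkoxide 7 (not isolated)
Conditions: 6 (5 equiv), MgCl2 (2 equiv), Et3N (4 equiv), THF, 65 °C; cold aq. citric acid work-up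
Reagents that add atoms: none
Why: Casnati–Skattebøl ortho-formylation, in which the magnesium phenoxide directs hydroxymethylation to the free ortho position (para is blocked) and a second formaldehyde oxidises the benzylic alkoxide 7 by hydride transfer, under conditions that should spare the silyl ether.

Step 6
Reactants: 8 5-[(1S)-1-(tert-butyldimethylsilyloxy)ethyl]-2-hydroxybenzaldehyde; 9 propargyl bromide
Product: 10 5-[(1S)-1-(tert-butyldimethylsilyloxy)ethyl]-2-(prop-2-yn-1-yloxy)benzaldehyde
Conditions: 9 (1.2 equiv), K2CO3 (1.5 equiv), DMF, rt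
Reagents that add atoms: none
Why: Williamson etherification of an acidic salicylaldehyde phenol with a reactive primary propargylic bromide (SN2), a routine alkylation for this substrate type.

Step 7
Reactants: 10 5-[(1S)-1-(tert-butyldimethylsilyloxy)ethyl]-2-(prop-2-yn-1-yloxy)benzaldehyde
Product: 11 5-[(1S)-1-(tert-butyldimethylsilyloxy)ethyl]-2-(propa-1,2-dien-1-yloxy)benzaldehyde
Conditions: KOtBu (0.15 equiv), THF/t-BuOH (10:1), 0 °C, short reaction time
Reagents that add atoms: none
Why: Base-catalysed propargyl-to-allenyl ether isomerisation (1,3-prototropic shift), in which tert-butoxide removes an O–CH2 proton and tert-butanol returns it to the alkyne terminus; the aldehyde has no α-hydrogen, and low loading and temperature should stop the shift at the allenyl ether.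

Step 8
Reactants: 11 5-[(1S)-1-(tert-butyldimethylsilyloxy)ethyl]-2-(propa-1,2-dien-1-yloxy)benzaldehyde; 12 bis(pinacolato)diboron
Product: 15 (2R,3R)-5-[(1S)-1-(tert-butyldimethylsilyloxy)ethyl]-2-[1-(4,4,5,5-tetramethyl-1,3,2-dioxaborolan-2-yl)ethenyl]-2,3-dihydro-1-benzofuran-3-ol, via (Z)-allylcopper 13 (not isolated), via O-boryl ether 14 (not isolated)
Conditions: CuCl (5 mol %), Ph-BPE (6 mol %, the one enantiomer that leads to 15), NaOtBu (10 mol %), 12 (1.1 equiv), THF, 0 °C to rt; aq. NH4Cl work-up
Reagents that add atoms: none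
Why: Proposed new method: LCu–Bpin, formed from CuCl, NaOtBu and B2pin2, should add syn across the terminal C=C of the allenyl ether on the face turned away from the aryloxy group, placing boron on the central carbon and copper on CH2 to give the (Z)-γ-aryloxy-β-boryl allylcopper 13, whose oxygen-bearing γ-carbon then attacks the ortho formyl carbon through a closed six-membered chair transition state, after which the copper alkoxide is borylated by B2pin2 to 14 with return of LCu–Bpin. The closest known reaction type is the copper-catalysed borylative coupling of allenes with carbonyl compounds through 2-boryl allylcopper species, known as an enantioselective three-component reaction and as a cyclisation of allene-tethered ketones to cis 2-alkenyl cycloalkanols; an allene that carries the tether oxygen itself and closes a dihydrobenzofuran has not been shown. Ring B closes in a 5-exo-trig mode at the carbonyl group, the C2–C3 bond being the only ring bond made. C2 and C3 are created together: their cis relation is fixed by the (Z) geometry of 13 and the two-atom aromatic tether, which admit only the chair with the aryloxy group axial and the aldehyde aryl group equatorial, and their (2R,3R) sense is set by the chiral bisphosphine on copper, which selects the aldehyde face while the distant (S) centre is a spectator. The step needs enantiofacial control (ligand), borylcupration of the allene ahead of boryl addition to the aldehyde (cumulated C=C bonds are expected to insert into Cu–B faster than an aryl aldehyde under bisphosphine ligation), boron at the central carbon (the general regiochemistry for allenes) and five- over seven-membered closure (γ-attack through the short ortho tether).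

Step 9
Reactants: 15 (2R,3R)-5-[(1S)-1-(tert-butyldimethylsilyloxy)ethyl]-2-[1-(4,4,5,5-tetramethyl-1,3,2-dioxaborolan-2-yl)ethenyl]-2,3-dihydro-1-benzofuran-3-ol; 16 isovaleric anhydride
Product: 17 (2R,3R)-5-[(1S)-1-(tert-butyldimethylsilyloxy)ethyl]-2-[1-(4,4,5,5-tetramethyl-1,3,2-dioxaborolan-2-yl)ethenyl]-2,3-dihydro-1-benzofuran-3-yl 3-methylbutanoate
Conditions: 16 (1.5 equiv), Et3N (2 equiv), DMAP (10 mol %), CH2Cl2, 0 °C to rt
Reagents that add atoms: none
Why: DMAP-catalysed acyl transfer to the C3 hydroxyl takes place at oxygen, so the C3 configuration is retained, and the alkenylboronate and silyl ether are inert to these conditions.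

Step 10
Reactants: 17 (2R,3R)-5-[(1S)-1-(tert-butyldimethylsilyloxy)ethyl]-2-[1-(4,4,5,5-tetramethyl-1,3,2-dioxaborolan-2-yl)ethenyl]-2,3-dihydro-1-benzofuran-3-yl 3-methylbutanoate
Product: 18 (2R,3R)-5-[(1S)-1-hydroxyethyl]-2-[1-(4,4,5,5-tetramethyl-1,3,2-dioxaborolan-2-yl)ethenyl]-2,3-dihydro-1-benzofuran-3-yl 3-methylbutanoate
Conditions: HF·pyridine, excess pyridine, THF, 0 °C to rt
Reagents that add atoms: none
Why: Fluoride-mediated cleavage of the Si–O bond under buffered, non-basic conditions should free the carbinol without ionising either benzylic C–O bond, without eliminating the C3 ester to a benzofuran and without harming the pinacol boronate.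

Step 11
Reactants: 18 (2R,3R)-5-[(1S)-1-hydroxyethyl]-2-[1-(4,4,5,5-tetramethyl-1,3,2-dioxaborolan-2-yl)ethenyl]-2,3-dihydro-1-benzofuran-3-yl 3-methylbutanoate; 19 3-methylbut-2-enoic acid
Product: 20 (1S)-1-{(2R,3R)-3-(3-methylbutanoyloxy)-2-[1-(4,4,5,5-tetramethyl-1,3,2-dioxaborolan-2-yl)ethenyl]-2,3-dihydro-1-benzofuran-5-yl}ethyl 3-methylbut-2-enoate
Conditions: 19 (1.5 equiv), DCC (1.5 equiv), DMAP (20 mol %), CH2Cl2, 0 °C to rt
Reagents that add atoms: none
Why: Steglich esterification activates the acid, not the alcohol, so the benzylic C–O bond is never broken and the (S) configuration is retained; the low temperature should limit deconjugation of the senecioyl group.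

Step 12
Reactants: 20 (1S)-1-{(2R,3R)-3-(3-methylbutanoyloxy)-2-[1-(4,4,5,5-tetramethyl-1,3,2-dioxaborolan-2-yl)ethenyl]-2,3-dihydro-1-benzofuran-5-yl}ethyl 3-methylbut-2-enoate; 21 chloroiodomethane
Product: 24 (1S)-1-[(2R,3R)-2-(3-hydroxyprop-1-en-2-yl)-3-(3-methylbutanoyloxy)-2,3-dihydro-1-benzofuran-5-yl]ethyl 3-methylbut-2-enoate, via boronate complex 22 (not isolated), via allylboronate 23 (not isolated)
Conditions: 21 (1.6 equiv), n-BuLi (1.3 equiv, slow addition), THF, −78 °C to rt; then NaBO3·4H2O, THF/H2O, rt
Reagents that add atoms: sodium perborate, [Na+].[O-]OB=O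
Why: Matteson homologation, in which chloromethyllithium formed by iodine–lithium exchange in the presence of the boronate adds to boron, the alkenyl group of 22 migrates to carbon with loss of chloride to give 23, and perborate then oxidises the C–B bond to the primary allylic alcohol without allylic transposition.

Step 13
Reactants: 24 (1S)-1-[(2R,3R)-2-(3-hydroxyprop-1-en-2-yl)-3-(3-methylbutanoyloxy)-2,3-dihydro-1-benzofuran-5-yl]ethyl 3-methylbut-2-enoate
Product: 25 (1S)-1-[(2R,3R)-3-(3-methylbutanoyloxy)-2-(3-oxoprop-1-en-2-yl)-2,3-dihydro-1-benzofuran-5-yl]ethyl 3-methylbut-2-enoate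
Conditions: activated MnO2 (excess), CH2Cl2, rt
Reagents that add atoms: none
Why: MnO2 oxidation is selective for allylic alcohols and neutral, so the base-sensitive enal, the allylic C2–H and both esters should be left alone when the sequence ends here.

**Compound list**

1 | 4'-hydroxyacetophenone | CC(=O)c1ccc(O)cc1 | starting material
2 | 1-[4-(tert-butyldimethylsilyloxy)phenyl]ethanone | CC(=O)c1ccc(O[Si](C)(C)C(C)(C)C)cc1 | intermediate
3 | (1S)-1-[4-(tert-butyldimethylsilyloxy)phenyl]ethanol | C[C@H](O)c1ccc(O[Si](C)(C)C(C)(C)C)cc1 | intermediate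
4 | tert-butyl{4-[(1S)-1-(tert-butyldimethylsilyloxy)ethyl]phenoxy}dimethylsilane | C[C@H](O[Si](C)(C)C(C)(C)C)c1ccc(O[Si](C)(C)C(C)(C)C)cc1 | intermediate
5 | 4-[(1S)-1-(tert-butyldimethylsilyloxy)ethyl]phenol | C[C@H](O[Si](C)(C)C(C)(C)C)c1ccc(O)cc1 | intermediate
6 | paraformaldehyde (written as the monomer) | C=O | starting material
7 | 2-(hydroxymethyl)-4-[(1S)-1-(tert-butyldimethylsilyloxy)ethyl]phenol, present as its magnesium salt | C[C@H](O[Si](C)(C)C(C)(C)C)c1ccc(O)c(CO)c1 | intermediate (not isolated)
8 | 5-[(1S)-1-(tert-butyldimethylsilyloxy)ethyl]-2-hydroxybenzaldehyde | C[C@H](O[Si](C)(C)C(C)(C)C)c1ccc(O)c(C=O)c1 | intermediate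
9 | propargyl bromide | C#CCBr | starting material
10 | 5-[(1S)-1-(tert-butyldimethylsilyloxy)ethyl]-2-(prop-2-yn-1-yloxy)benzaldehyde | C#CCOc1ccc([C@H](C)O[Si](C)(C)C(C)(C)C)cc1C=O | intermediate
11 | 5-[(1S)-1-(tert-butyldimethylsilyloxy)ethyl]-2-(propa-1,2-dien-1-yloxy)benzaldehyde | C=C=COc1ccc([C@H](C)O[Si](C)(C)C(C)(C)C)cc1C=O | intermediate
12 | bis(pinacolato)diboron | CC1(C)OB(OC1(C)C)B1OC(C)(C)C(C)(C)O1 | starting material
13 | (Z)-3-aryloxy-2-(pinacolboryl)allylcopper, CH2Cu cis to the aryloxy group, bisphosphine on copper not drawn | [Cu]C/C(B1OC(C)(C)C(C)(C)O1)=C\Oc1ccc([C@H](C)O[Si](C)(C)C(C)(C)C)cc1C=O | intermediate (not isolated)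
14 | O-pinacolboryl ether of 15 | C=C(B1OC(C)(C)C(C)(C)O1)[C@H]1Oc2ccc([C@H](C)O[Si](C)(C)C(C)(C)C)cc2[C@H]1OB1OC(C)(C)C(C)(C)O1 | intermediate (not isolated)
15 | (2R,3R)-5-[(1S)-1-(tert-butyldimethylsilyloxy)ethyl]-2-[1-(4,4,5,5-tetramethyl-1,3,2-dioxaborolan-2-yl)ethenyl]-2,3-dihydro-1-benzofuran-3-ol (2,3-cis) | C=C(B1OC(C)(C)C(C)(C)O1)[C@H]1Oc2ccc([C@H](C)O[Si](C)(C)C(C)(C)C)cc2[C@H]1O | intermediate
16 | isovaleric anhydride | CC(C)CC(=O)OC(=O)CC(C)C | starting material
17 | (2R,3R)-5-[(1S)-1-(tert-butyldimethylsilyloxy)ethyl]-2-[1-(4,4,5,5-tetramethyl-1,3,2-dioxaborolan-2-yl)ethenyl]-2,3-dihydro-1-benzofuran-3-yl 3-methylbutanoate | C=C(B1OC(C)(C)C(C)(C)O1)[C@H]1Oc2ccc([C@H](C)O[Si](C)(C)C(C)(C)C)cc2[C@H]1OC(=O)CC(C)C | intermediate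
18 | (2R,3R)-5-[(1S)-1-hydroxyethyl]-2-[1-(4,4,5,5-tetramethyl-1,3,2-dioxaborolan-2-yl)ethenyl]-2,3-dihydro-1-benzofuran-3-yl 3-methylbutanoate | C=C(B1OC(C)(C)C(C)(C)O1)[C@H]1Oc2ccc([C@H](C)O)cc2[C@H]1OC(=O)CC(C)C | intermediate
19 | 3-methylbut-2-enoic acid (senecioic acid) | CC(C)=CC(=O)O | starting material
20 | (1S)-1-{(2R,3R)-3-(3-methylbutanoyloxy)-2-[1-(4,4,5,5-tetramethyl-1,3,2-dioxaborolan-2-yl)ethenyl]-2,3-dihydro-1-benzofuran-5-yl}ethyl 3-methylbut-2-enoate | C=C(B1OC(C)(C)C(C)(C)O1)[C@H]1Oc2ccc([C@H](C)OC(=O)C=C(C)C)cc2[C@H]1OC(=O)CC(C)C | intermediate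
21 | chloroiodomethane | ClCI | starting material
22 | lithium (chloromethyl)boronate complex of 20 | [Li+].C=C([B-]1(CCl)OC(C)(C)C(C)(C)O1)[C@H]1Oc2ccc([C@H](C)OC(=O)C=C(C)C)cc2[C@H]1OC(=O)CC(C)C | intermediate (not isolated)
23 | (1S)-1-{(2R,3R)-3-(3-methylbutanoyloxy)-2-[3-(4,4,5,5-tetramethyl-1,3,2-dioxaborolan-2-yl)prop-1-en-2-yl]-2,3-dihydro-1-benzofuran-5-yl}ethyl 3-methylbut-2-enoate | C=C(CB1OC(C)(C)C(C)(C)O1)[C@H]1Oc2ccc([C@H](C)OC(=O)C=C(C)C)cc2[C@H]1OC(=O)CC(C)C | intermediate (not isolated)
24 | (1S)-1-[(2R,3R)-2-(3-hydroxyprop-1-en-2-yl)-3-(3-methylbutanoyloxy)-2,3-dihydro-1-benzofuran-5-yl]ethyl 3-methylbut-2-enoate | C=C(CO)[C@H]1Oc2ccc([C@H](C)OC(=O)C=C(C)C)cc2[C@H]1OC(=O)CC(C)C | intermediate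
25 | (1S)-1-[(2R,3R)-3-(3-methylbutanoyloxy)-2-(3-oxoprop-1-en-2-yl)-2,3-dihydro-1-benzofuran-5-yl]ethyl 3-methylbut-2-enoate (CNP0325942.1) | C=C(C=O)[C@H]1Oc2ccc([C@H](C)OC(=O)C=C(C)C)cc2[C@H]1OC(=O)CC(C)C | target

**Step count**

Total: 13 steps. Longest linear sequence: 13 steps, from 1.

**Steps most likely to fail**

1. Step 8 (key step). The boryl group may be transferred to the formyl carbon before the allene reacts, the borylcupration may take the other regiochemistry on this oxygen-substituted allene, or the ligand may distinguish the aldehyde faces poorly. The fallback uses known chemistry, avoids the allene altogether, sets out from 8 and comes back to the route at 24. O-Alkylation of 8 with chloroacetone (K2CO3, acetone) would give the aryloxyacetone aldehyde F1. A proline-catalysed intramolecular 5-enolexo aldol reaction (DMF, rt, with the proline antipode that leads to the (2S,3R) product) closes the same C2–C3 bond and should give the cis 2-acetyl-3-hydroxy-2,3-dihydrobenzofuran F2; any stereoisomer formed alongside is diastereomeric because of the (S) side chain and would be removed by chromatography. Methylenation of the ketone under non-basic conditions (excess Cp2Ti(μ-Cl)(μ-CH2)AlMe2, THF/pyridine, −40 to 0 °C) gives the 2-isopropenyl alcohol F3. Acylation with 16 (Et3N, DMAP) gives the isovalerate F4, HF·pyridine gives the free carbinol F5, and DCC/DMAP with 19 gives the isopropenyl diester F6. Riley allylic oxidation of the isopropenyl methyl group (catalytic SeO2, t-BuOOH, CH2Cl2), which should be preferred over the methine C2–H and over the electron-poor senecioate, then leads to 24.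

2. Step 12. Chloromethyllithium or n-BuLi may attack the two ester carbonyl groups in competition with ate-complex formation at the hindered boron, and a second insertion may over-homologate the allylboronate. The fallback sets out from 20 and comes back at 24 without any organolithium. Iododeboronation of 20 (NaI, TsN(Cl)Na, THF/H2O, rt) would give the alkenyl iodide F7. Stille coupling of F7 with Bu3SnCH2OH (Pd(PPh3)4, dioxane, 90 °C) then installs the hydroxymethyl carbon directly and gives 24.

3. Step 7. Tert-butoxide may add to the free formyl group, or the propargylic/allenyl carbanion may cyclise onto it, when only a proton shift is wanted. The fallback masks the aldehyde without acid, sets out from 10 and comes back at 11. Condensation of 10 with N,N'-dimethylethane-1,2-diamine (toluene, 4 Å molecular sieves, rt) would give the imidazolidine F8. The same KOtBu isomerisation then gives the allenyloxy imidazolidine F9. Hydrolysis of the aminal on wet silica gel or with cold aqueous citric acid, mild enough for the aryl allenyl ether and the silyl ether, releases 11.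

**Further compounds**

F1 | step 8 | 5-[(1S)-1-(tert-butyldimethylsilyloxy)ethyl]-2-(2-oxopropoxy)benzaldehyde | CC(=O)COc1ccc([C@H](C)O[Si](C)(C)C(C)(C)C)cc1C=O
F2 | step 8 | 1-{(2S,3R)-5-[(1S)-1-(tert-butyldimethylsilyloxy)ethyl]-3-hydroxy-2,3-dihydro-1-benzofuran-2-yl}ethanone (2,3-cis) | CC(=O)[C@H]1Oc2ccc([C@H](C)O[Si](C)(C)C(C)(C)C)cc2[C@H]1O
F3 | step 8 | (2R,3R)-5-[(1S)-1-(tert-butyldimethylsilyloxy)ethyl]-2-(prop-1-en-2-yl)-2,3-dihydro-1-benzofuran-3-ol | C=C(C)[C@H]1Oc2ccc([C@H](C)O[Si](C)(C)C(C)(C)C)cc2[C@H]1O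
F4 | step 8 | (2R,3R)-5-[(1S)-1-(tert-butyldimethylsilyloxy)ethyl]-2-(prop-1-en-2-yl)-2,3-dihydro-1-benzofuran-3-yl 3-methylbutanoate | C=C(C)[C@H]1Oc2ccc([C@H](C)O[Si](C)(C)C(C)(C)C)cc2[C@H]1OC(=O)CC(C)C
F5 | step 8 | (2R,3R)-5-[(1S)-1-hydroxyethyl]-2-(prop-1-en-2-yl)-2,3-dihydro-1-benzofuran-3-yl 3-methylbutanoate | C=C(C)[C@H]1Oc2ccc([C@H](C)O)cc2[C@H]1OC(=O)CC(C)C
F6 | step 8 | (1S)-1-[(2R,3R)-3-(3-methylbutanoyloxy)-2-(prop-1-en-2-yl)-2,3-dihydro-1-benzofuran-5-yl]ethyl 3-methylbut-2-enoate | C=C(C)[C@H]1Oc2ccc([C@H](C)OC(=O)C=C(C)C)cc2[C@H]1OC(=O)CC(C)C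
F7 | step 12 | (1S)-1-[(2S,3R)-2-(1-iodoethenyl)-3-(3-methylbutanoyloxy)-2,3-dihydro-1-benzofuran-5-yl]ethyl 3-methylbut-2-enoate (same spatial arrangement as 20; the C2 descriptor changes because of iodine) | C=C(I)[C@H]1Oc2ccc([C@H](C)OC(=O)C=C(C)C)cc2[C@H]1OC(=O)CC(C)C
F8 | step 7 | 2-{5-[(1S)-1-(tert-butyldimethylsilyloxy)ethyl]-2-(prop-2-yn-1-yloxy)phenyl}-1,3-dimethylimidazolidine | C#CCOc1ccc([C@H](C)O[Si](C)(C)C(C)(C)C)cc1C1N(C)CCN1C
F9 | step 7 | 2-{5-[(1S)-1-(tert-butyldimethylsilyloxy)ethyl]-2-(propa-1,2-dien-1-yloxy)phenyl}-1,3-dimethylimidazolidine | C=C=COc1ccc([C@H](C)O[Si](C)(C)C(C)(C)C)cc1C1N(C)CCN1C
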